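**Plan**
- Retrosynthesis: the side chain is cut first at the C(sp2)–C(sp3) bond between the vinylic CH of the fourth (E)-C(CH3)=CH unit (counted from the isopropylidene end) and its allylic CH2. Then the pyran ring is opened at O1–C8a and the styrenic C4–C4a bond is cut. The remaining C25 head chain goes back to geranylgeraniol, a C3 propargyl unit, CH3 and CH2O.
- Enabling feature: that bond ends a 2-methylalk-1-enyl unit, R–C(CH3)=CH–, which is exactly what syn-methylmetalation of a terminal alkyne writes. Alkyne, Me3Al and a homoallylic iodide are therefore joined in one operation that makes the C–CH3 bond, fixes the E geometry and forms the fragment-joining bond.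
- Forward order: geranylgeraniol → C23 enyne → all-E C25 allylic alcohol → epoxide → (R)-tertiary propargylic alcohol. Sonogashira coupling to a prefabricated bromo-iodo arene (ring A), Lindlar reduction and intramolecular aryl etherification close the pyran (ring B). The chain terminus is then turned into a homoallylic iodide, the farnesyl-derived enyne is joined, and the silyl group is removed.
- Stereochemistry: C2 (R) comes from a Sharpless epoxidation with D-(−)-diethyl tartrate, and its C–O bond is never broken afterwards. Six E alkenes come from farnesyl bromide and geranylgeraniol, two from syn-methylalumination; the chromene Z alkene comes from Lindlar reduction.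

Key step: step 18

Remark (assumption): compounds that contain the 2H-chromene (23 onwards) are handled below about 60 °C and with exclusion of light, because 2H-chromenes can racemise at C2 by reversible electrocyclic ring opening. C2 is R with the priorities O > C3 > chain CH2 > CH3.

Step 1
Reactants: 1 (2E,6E)-farnesyl bromide; 2 1-(trimethylsilyl)propyne
Product: 4 (5E,9E)-6,10,14-trimethylpentadeca-5,9,13-trien-1-yne, via silylalkyne 3 (not isolated)
Conditions: 2, n-BuLi, THF, −78 → −20 °C; then 1, −78 °C → rt; crude 3: K2CO3, MeOH, rt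
Reagents that add atoms: none
Why: SN2 alkylation of the propargylic lithium reagent of 2 at the primary allylic bromide (the silyl group blocks the alkyne terminus and suppresses allene formation), followed by base-mediated C–Si methanolysis, should give the terminal enyne with both farnesyl E alkenes unchanged.

Step 2
Reactants: 5 all-E-geranylgeraniol
Product: 6 all-E-geranylgeranyl bromide
Conditions: PBr3, Et2O, −10 → 0 °C; used crude
Reagents that add atoms: phosphorus tribromide, BrP(Br)Br
Why: bromination of a primary allylic alcohol through its phosphite ester (SN2) at low temperature should proceed without allylic transposition or E/Z isomerisation.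

Step 3
Reactants: 6 all-E-geranylgeranyl bromide; 2 1-(trimethylsilyl)propyne
Product: 8 (5E,9E,13E)-6,10,14,18-tetramethylnonadeca-5,9,13,17-tetraen-1-yne, via silylalkyne 7 (not isolated)
Conditions: 2, n-BuLi, THF, −78 → −20 °C; then 6, −78 °C → rt; crude 7: K2CO3, MeOH, rt
Reagents that add atoms: none
Why: the same propargylic SN2 alkylation and desilylation as in step 1 should extend the C20 chain by the three carbons that become C2, C3 and the first chain CH2 of the chromene unit.

Step 4
Reactants: 8 C23 tetraenyne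
Product: 11 (2E,6E,10E,14E)-3,7,11,15,19-pentamethylicosa-2,6,10,14,18-pentaen-1-ol, via alkenylalane 9 (not isolated), via lithium alanate 10 (not isolated)
Conditions: Me3Al, Cp2ZrCl2 (0.25 equiv), ClCH2CH2Cl, rt; volatiles removed; n-BuLi, hexane/THF, −78 → 0 °C; (CH2O)n, rt; 3 M HCl
Reagents that add atoms: trimethylaluminium, C[Al](C)C; paraformaldehyde (formaldehyde unit), C=O
Why: Negishi zirconium-catalysed carboalumination adds CH3 and Al syn across the terminal alkyne (CH3 to the internal carbon), and hydroxymethylation of the derived alanate with retention should give the 2E allylic alcohol as one geometric isomer.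

Step 5
Reactants: 11 all-E C25 allylic alcohol
Product: 12 (2R,3R)-2,3-epoxy alcohol
Conditions: Ti(OiPr)4 (5 mol %), D-(−)-diethyl tartrate [(S,S), 7 mol %], t-BuOOH, 4 Å molecular sieves, CH2Cl2, −20 °C
Reagents that add atoms: tert-butyl hydroperoxide, CC(C)(C)OO
Why: Sharpless asymmetric epoxidation touches only the allylic-alcohol alkene, and the D-(−)-tartrate complex delivers oxygen to the face that gives the (2R,3R)-epoxide (as for geraniol), which sets the future chromene C2 as R.

Step 6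
Reactants: 12 (2R,3R)-epoxy alcohol
Product: 13 epoxy chloride (same spatial arrangement; the CIP label of the CH carbon becomes S)
Conditions: PPh3, CCl4, NaHCO3, 60 °C
Reagents that add atoms: tetrachloromethane, ClC(Cl)(Cl)Cl
Why: Appel chlorination replaces the primary hydroxyl by SN2 at CH2 under neutral conditions, so the epoxide and both stereocentres should stay untouched.

Step 7
Reactants: 13 epoxy chloride
Product: 15 (3R,6E,10E,14E)-3,7,11,15,19-pentamethylicosa-6,10,14,18-tetraen-1-yn-3-ol, via chloroalkenolate 14 (not isolated)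
Conditions: n-BuLi (3.5 equiv), THF, −78 → −30 °C; aq. NH4Cl
Reagents that add atoms: none
Why: base-induced eliminative opening of a 2,3-epoxy chloride (deprotonation next to chlorine, β-elimination that breaks the secondary C–O bond, then dehydrochlorination) should give the terminal alkyne, while the tertiary C–O bond is never broken and the carbinol stays R.

Step 8
Reactants: 16 4-amino-2,3-dimethylphenol
Product: 17 2,3-dimethyl-4-[(triisopropylsilyl)oxy]aniline
Conditions: i-Pr3SiCl, imidazole, DMF, rt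
Reagents that add atoms: chlorotriisopropylsilane, CC(C)[Si](Cl)(C(C)C)C(C)C
Why: silylation should occur at the phenol oxygen, since any N-silyl aniline formed does not survive aqueous work-up.

Step 9
Reactants: 17 silyloxyaniline
Product: 18 6-iodo-2,3-dimethyl-4-[(triisopropylsilyl)oxy]aniline
Conditions: N-iodosuccinimide, MeCN, 0 °C, dark
Reagents that add atoms: N-iodosuccinimide, O=C1CCC(=O)N1I
Why: electrophilic aromatic iodination is directed by the amino group to its only free ortho position (para is blocked and the other free CH is shielded by the silyl ether).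

Step 10
Reactants: 18 iodoaniline
Product: 20 (4-bromo-5-iodo-2,3-dimethylphenoxy)triisopropylsilane, via diazonium salt 19 (not isolated)
Conditions: t-BuONO, CuBr2, MeCN, 0 °C → rt
Reagents that add atoms: copper dibromide, Br[Cu]Br
Why: Sandmeyer bromination under non-aqueous diazotisation should replace the amino group by bromine through an aryl radical and bromine transfer from copper, leaving the silyl ether and the C–I bond in place.

Step 11
Reactants: 15 (R)-alkynol; 20 bromo-iodo arene
Product: 21 (3R)-1-aryl-alk-1-yn-3-ol (aryl = 2-bromo-3,4-dimethyl-5-silyloxyphenyl)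
Conditions: PdCl2(PPh3)2 (3 mol %), CuI (5 mol %), Et3N/THF, rt → 40 °C
Reagents that add atoms: none
Why: Sonogashira coupling should be selective for the C–I bond over the hindered C–Br bond in oxidative addition to zerovalent palladium, and the tertiary propargylic alcohol needs no protection.

Step 12
Reactants: 21 aryl alkynol
Product: 22 (1Z,3R)-1-aryl-alk-1-en-3-ol
Conditions: H2 (1 atm), Pd/CaCO3 poisoned with Pb(OAc)2, quinoline, EtOAc, rt
Reagents that add atoms: none
Why: Lindlar semi-hydrogenation adds H2 syn to the alkyne and should stop at the Z alkene without touching the trisubstituted alkenes or the aryl bromide.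

Step 13
Reactants: 22 (Z)-bromoaryl allylic alcohol
Product: 23 (2R)-6-silyloxy-2H-chromene with the tetraenyl side chain
Conditions: Pd(OAc)2 (5 mol %), 2-(di-tert-butylphosphino)-1,1′-binaphthyl (6 mol %), Cs2CO3, toluene, 50 °C, dark
Reagents that add atoms: none
Why: palladium-catalysed intramolecular C–O coupling (Buchwald–Hartwig etherification) should close ring B by reductive elimination from a seven-membered palladacycle, because the Z alkene holds the β-hydrogen-free tertiary alkoxide next to the aryl–Pd bond, and C2 stays R since only the aryl C–Br bond is exchanged.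

Step 14
Reactants: 23 chromene silyl ether
Product: 25 terminal (2E)-enal, via allylic alcohol 24 (not isolated)
Conditions: SeO2 (0.3 equiv), t-BuOOH, salicylic acid (cat.), CH2Cl2, 0 °C → rt, stopped at partial conversion; then MnO2, CH2Cl2, rt
Reagents that add atoms: tert-butyl hydroperoxide (terminal oxygen source), CC(C)(C)OO; selenium dioxide (catalytic oxygen carrier), O=[Se]=O
Why: Riley allylic oxidation (ene reaction, then [2,3]-sigmatropic shift) should oxidise the E methyl of the terminal isopropylidene, the most accessible ene donor of the chain, and MnO2 should converge alcohol and aldehyde to the E enal.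

Step 15
Reactants: 25 enal
Product: 26 terminal (E)-1,3-diene
Conditions: Ph3PCH3Br, NaN(SiMe3)2, THF, 0 °C; then 25, −78 → 0 °C
Reagents that add atoms: methyltriphenylphosphonium bromide, C[P+](c1ccccc1)(c1ccccc1)c1ccccc1.[Br-]
Why: Wittig methylenation of the unhindered enal should add the carbon that becomes the coupling CH2 without moving the E trisubstituted alkene.

Step 16
Reactants: 26 diene
Product: 28 primary homoallylic alcohol, via alkylborane 27 (not isolated)
Conditions: 9-BBN, THF, 0 °C → rt; then aq. NaOH, H2O2, 0 °C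
Reagents that add atoms: hydrogen peroxide, OO
Why: hydroboration–oxidation with the bulky 9-BBN should add anti-Markovnikov to the only monosubstituted alkene (the vinyl end of the diene), faster than to the trisubstituted alkenes or the hindered chromene alkene, and oxidation with retention gives the primary alcohol.

Step 17
Reactants: 28 homoallylic alcohol
Product: 29 homoallylic iodide
Conditions: PPh3, I2, imidazole, CH2Cl2, 0 °C, dark
Reagents that add atoms: iodine, II
Why: Appel-type iodination (SN2 displacement of the alkoxyphosphonium by iodide) should convert the primary alcohol without touching the alkenes.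

Step 18
Reactants: 4 C18 trienyne; 29 homoallylic iodide
Product: 32 plastochromenol-8 triisopropylsilyl ether, via alkenylalane 30 (not isolated), via alkenylzinc bromide 31 (not isolated)
Conditions: 4 (1.5 equiv), Me3Al, Cp2ZrCl2 (0.25 equiv), ClCH2CH2Cl, rt; volatiles removed in vacuo; ZnBr2, THF, 0 °C; then 29, PdCl2(IPr)(3-chloropyridine) (5 mol %; IPr = 1,3-bis(2,6-diisopropylphenyl)imidazol-2-ylidene), LiBr, THF/NMP, rt, dark
Reagents that add atoms: trimethylaluminium, C[Al](C)C
Why: Proposed new method: Cp2ZrCl2-catalysed syn-methylalumination of the terminal alkyne of 4 (CH3 to the internal carbon, Al to the terminal carbon, no other π bond reacts) gives the (E)-2-methylalkenylalane 30, whose sp2 C–Al bond is exchanged by ZnBr2 to the alkenylzinc bromide 31; zerovalent palladium bearing a bulky N-heterocyclic carbene then inserts into the primary C–I bond of 29 by SN2-like oxidative addition, transmetalates with 31 and reductively eliminates the C(sp2)–C(sp3) bond. The closest known reaction types are the one-pot zirconium-catalysed carboalumination/palladium-catalysed cross-coupling of alkynes with aryl, alkenyl, allyl and benzyl halides and the Negishi coupling of alkenylzinc halides with unactivated primary alkyl halides; what is new is their union with a β-hydrogen-bearing homoallylic iodide as the electrophile of the tandem process. No ring is closed and no stereocentre is formed; the one stereo-element created is the E trisubstituted alkene, which is controlled by the syn addition of CH3–Al across the alkyne and kept because transmetalation and reductive elimination are stereoretentive. The step needs regioselective methylmetalation (secured by the terminal alkyne and the zirconocene catalyst), alkenyl rather than methyl transfer to palladium (secured by removing excess Me3Al before ZnBr2 is added and by the faster transfer of sp2 carbon), and reductive elimination faster than β-hydride elimination of the homoallylpalladium species, which would return diene 26 (secured by the bulky carbene ligand and room temperature). The chromene ring, the silyl ether and C2 of 29 should not be affected at room temperature in the dark.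

Step 19
Reactants: 32 silyl ether
Product: 33 plastochromenol-8
Conditions: Bu4NF, AcOH, THF, 0 °C, argon, dark
Reagents that add atoms: none
Why: fluoride-induced cleavage of the aryl silyl ether (Si–F bond formation), buffered with acetic acid so that the electron-rich phenoxide is not exposed to base and air, should release the chromenol without touching C2 or the polyene.

**Compound list**
1 | (2E,6E)-1-bromo-3,7,11-trimethyldodeca-2,6,10-triene [(E,E)-farnesyl bromide] | CC(C)=CCC/C(C)=C/CC/C(C)=C/CBr | starting material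
2 | trimethyl(prop-1-yn-1-yl)silane [1-(trimethylsilyl)propyne] | CC#C[Si](C)(C)C | starting material
3 | trimethyl[(5E,9E)-6,10,14-trimethylpentadeca-5,9,13-trien-1-yn-1-yl]silane | CC(C)=CCC/C(C)=C/CC/C(C)=C/CCC#C[Si](C)(C)C | intermediate
4 | (5E,9E)-6,10,14-trimethylpentadeca-5,9,13-trien-1-yne | CC(C)=CCC/C(C)=C/CC/C(C)=C/CCC#C | intermediate
5 | (2E,6E,10E)-3,7,11,15-tetramethylhexadeca-2,6,10,14-tetraen-1-ol (all-E-geranylgeraniol) | CC(C)=CCC/C(C)=C/CC/C(C)=C/CC/C(C)=C/CO | starting material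
6 | (2E,6E,10E)-1-bromo-3,7,11,15-tetramethylhexadeca-2,6,10,14-tetraene | CC(C)=CCC/C(C)=C/CC/C(C)=C/CC/C(C)=C/CBr | intermediate
7 | trimethyl[(5E,9E,13E)-6,10,14,18-tetramethylnonadeca-5,9,13,17-tetraen-1-yn-1-yl]silane | CC(C)=CCC/C(C)=C/CC/C(C)=C/CC/C(C)=C/CCC#C[Si](C)(C)C | intermediate
8 | (5E,9E,13E)-6,10,14,18-tetramethylnonadeca-5,9,13,17-tetraen-1-yne | CC(C)=CCC/C(C)=C/CC/C(C)=C/CC/C(C)=C/CCC#C | intermediate
9 | dimethyl[(1E,5E,9E,13E)-2,6,10,14,18-pentamethylnonadeca-1,5,9,13,17-pentaen-1-yl]alumane | CC(C)=CCC/C(C)=C/CC/C(C)=C/CC/C(C)=C/CC/C(C)=C/[Al](C)C | intermediate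
10 | lithium butyl(dimethyl)[(1E,5E,9E,13E)-2,6,10,14,18-pentamethylnonadeca-1,5,9,13,17-pentaen-1-yl]aluminate | CC(C)=CCC/C(C)=C/CC/C(C)=C/CC/C(C)=C/CC/C(C)=C/[Al-](C)(C)CCCC.[Li+] | intermediate
11 | (2E,6E,10E,14E)-3,7,11,15,19-pentamethylicosa-2,6,10,14,18-pentaen-1-ol | CC(C)=CCC/C(C)=C/CC/C(C)=C/CC/C(C)=C/CC/C(C)=C/CO | intermediate
12 | [(2R,3R)-3-methyl-3-[(3E,7E,11E)-4,8,12,16-tetramethylheptadeca-3,7,11,15-tetraen-1-yl]oxiran-2-yl]methanol | CC(C)=CCC/C(C)=C/CC/C(C)=C/CC/C(C)=C/CC[C@@]1(C)O[C@@H]1CO | intermediate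
13 | (2R,3S)-3-(chloromethyl)-2-methyl-2-[(3E,7E,11E)-4,8,12,16-tetramethylheptadeca-3,7,11,15-tetraen-1-yl]oxirane | CC(C)=CCC/C(C)=C/CC/C(C)=C/CC/C(C)=C/CC[C@@]1(C)O[C@@H]1CCl | intermediate
14 | lithium (1E,3R,6E,10E,14E)-1-chloro-3,7,11,15,19-pentamethylicosa-1,6,10,14,18-pentaen-3-olate (E shown; either chloroalkene geometry converges on 15) | CC(C)=CCC/C(C)=C/CC/C(C)=C/CC/C(C)=C/CC[C@@](C)([O-])/C=C/Cl.[Li+] | intermediate
15 | (3R,6E,10E,14E)-3,7,11,15,19-pentamethylicosa-6,10,14,18-tetraen-1-yn-3-ol | CC(C)=CCC/C(C)=C/CC/C(C)=C/CC/C(C)=C/CC[C@@](C)(O)C#C | intermediate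
16 | 4-amino-2,3-dimethylphenol | Nc1ccc(O)c(C)c1C | starting material
17 | 2,3-dimethyl-4-[(triisopropylsilyl)oxy]aniline | Nc1ccc(O[Si](C(C)C)(C(C)C)C(C)C)c(C)c1C | intermediate
18 | 6-iodo-2,3-dimethyl-4-[(triisopropylsilyl)oxy]aniline | Nc1c(I)cc(O[Si](C(C)C)(C(C)C)C(C)C)c(C)c1C | intermediate
19 | 6-iodo-2,3-dimethyl-4-[(triisopropylsilyl)oxy]benzenediazonium bromide | N#[N+]c1c(I)cc(O[Si](C(C)C)(C(C)C)C(C)C)c(C)c1C.[Br-] | intermediate
20 | (4-bromo-5-iodo-2,3-dimethylphenoxy)triisopropylsilane | Brc1c(I)cc(O[Si](C(C)C)(C(C)C)C(C)C)c(C)c1C | intermediate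
21 | (3R,6E,10E,14E)-1-{2-bromo-3,4-dimethyl-5-[(triisopropylsilyl)oxy]phenyl}-3,7,11,15,19-pentamethylicosa-6,10,14,18-tetraen-1-yn-3-ol | CC(C)=CCC/C(C)=C/CC/C(C)=C/CC/C(C)=C/CC[C@@](C)(O)C#Cc1cc(O[Si](C(C)C)(C(C)C)C(C)C)c(C)c(C)c1Br | intermediate
22 | (1Z,3R,6E,10E,14E)-1-{2-bromo-3,4-dimethyl-5-[(triisopropylsilyl)oxy]phenyl}-3,7,11,15,19-pentamethylicosa-1,6,10,14,18-pentaen-3-ol | CC(C)=CCC/C(C)=C/CC/C(C)=C/CC/C(C)=C/CC[C@@](C)(O)/C=C\c1cc(O[Si](C(C)C)(C(C)C)C(C)C)c(C)c(C)c1Br | intermediate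
23 | triisopropyl({(2R)-2,7,8-trimethyl-2-[(3E,7E,11E)-4,8,12,16-tetramethylheptadeca-3,7,11,15-tetraen-1-yl]-2H-chromen-6-yl}oxy)silane | CC(C)=CCC/C(C)=C/CC/C(C)=C/CC/C(C)=C/CC[C@]1(C)C=Cc2cc(O[Si](C(C)C)(C(C)C)C(C)C)c(C)c(C)c2O1 | intermediate
24 | (2E,6E,10E,14E)-2,6,10,14-tetramethyl-17-{(2R)-2,7,8-trimethyl-6-[(triisopropylsilyl)oxy]-2H-chromen-2-yl}heptadeca-2,6,10,14-tetraen-1-ol | OC/C(C)=C/CC/C(C)=C/CC/C(C)=C/CC/C(C)=C/CC[C@]1(C)C=Cc2cc(O[Si](C(C)C)(C(C)C)C(C)C)c(C)c(C)c2O1 | intermediate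
25 | (2E,6E,10E,14E)-2,6,10,14-tetramethyl-17-{(2R)-2,7,8-trimethyl-6-[(triisopropylsilyl)oxy]-2H-chromen-2-yl}heptadeca-2,6,10,14-tetraenal | O=C/C(C)=C/CC/C(C)=C/CC/C(C)=C/CC/C(C)=C/CC[C@]1(C)C=Cc2cc(O[Si](C(C)C)(C(C)C)C(C)C)c(C)c(C)c2O1 | intermediate
26 | triisopropyl({(2R)-2,7,8-trimethyl-2-[(3E,7E,11E,15E)-4,8,12,16-tetramethyloctadeca-3,7,11,15,17-pentaen-1-yl]-2H-chromen-6-yl}oxy)silane | C=C/C(C)=C/CC/C(C)=C/CC/C(C)=C/CC/C(C)=C/CC[C@]1(C)C=Cc2cc(O[Si](C(C)C)(C(C)C)C(C)C)c(C)c(C)c2O1 | intermediate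
27 | 9-[(3E,7E,11E,15E)-3,7,11,15-tetramethyl-18-{(2R)-2,7,8-trimethyl-6-[(triisopropylsilyl)oxy]-2H-chromen-2-yl}octadeca-3,7,11,15-tetraen-1-yl]-9-borabicyclo[3.3.1]nonane | C1CCC2CCCC1B2CC/C(C)=C/CC/C(C)=C/CC/C(C)=C/CC/C(C)=C/CC[C@]3(C)C=Cc4cc(O[Si](C(C)C)(C(C)C)C(C)C)c(C)c(C)c4O3 | intermediate
28 | (3E,7E,11E,15E)-3,7,11,15-tetramethyl-18-{(2R)-2,7,8-trimethyl-6-[(triisopropylsilyl)oxy]-2H-chromen-2-yl}octadeca-3,7,11,15-tetraen-1-ol | OCC/C(C)=C/CC/C(C)=C/CC/C(C)=C/CC/C(C)=C/CC[C@]1(C)C=Cc2cc(O[Si](C(C)C)(C(C)C)C(C)C)c(C)c(C)c2O1 | intermediate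
29 | {[(2R)-2-[(3E,7E,11E,15E)-18-iodo-4,8,12,16-tetramethyloctadeca-3,7,11,15-tetraen-1-yl]-2,7,8-trimethyl-2H-chromen-6-yl]oxy}triisopropylsilane | ICC/C(C)=C/CC/C(C)=C/CC/C(C)=C/CC/C(C)=C/CC[C@]1(C)C=Cc2cc(O[Si](C(C)C)(C(C)C)C(C)C)c(C)c(C)c2O1 | intermediate
30 | dimethyl[(1E,5E,9E)-2,6,10,14-tetramethylpentadeca-1,5,9,13-tetraen-1-yl]alumane | CC(C)=CCC/C(C)=C/CC/C(C)=C/CC/C(C)=C/[Al](C)C | intermediate
31 | bromo[(1E,5E,9E)-2,6,10,14-tetramethylpentadeca-1,5,9,13-tetraen-1-yl]zinc | CC(C)=CCC/C(C)=C/CC/C(C)=C/CC/C(C)=C/[Zn]Br | intermediate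
32 | triisopropyl({(2R)-2,7,8-trimethyl-2-[(3E,7E,11E,15E,19E,23E,27E)-4,8,12,16,20,24,28,32-octamethyltritriaconta-3,7,11,15,19,23,27,31-octaen-1-yl]-2H-chromen-6-yl}oxy)silane | CC(C)=CCC/C(C)=C/CC/C(C)=C/CC/C(C)=C/CC/C(C)=C/CC/C(C)=C/CC/C(C)=C/CC/C(C)=C/CC[C@]1(C)C=Cc2cc(O[Si](C(C)C)(C(C)C)C(C)C)c(C)c(C)c2O1 | intermediate
33 | (2R)-2,7,8-trimethyl-2-[(3E,7E,11E,15E,19E,23E,27E)-4,8,12,16,20,24,28,32-octamethyltritriaconta-3,7,11,15,19,23,27,31-octaen-1-yl]-2H-chromen-6-ol (plastochromenol-8) | CC(C)=CCC/C(C)=C/CC/C(C)=C/CC/C(C)=C/CC/C(C)=C/CC/C(C)=C/CC/C(C)=C/CC/C(C)=C/CC[C@]1(C)C=Cc2cc(O)c(C)c(C)c2O1 | target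

**Step count**
Total: 19 steps. Longest linear sequence: 15 steps (steps 2–7 and 11–19, from geranylgeraniol).

**Steps most likely to fail**

1. Step 18 (Proposed new method). After oxidative addition, β-hydride elimination of the homoallylpalladium species or methyl transfer from aluminium may outrun alkenyl transfer, so that the iodide is consumed without fragment union. The fallback uses known chemistry, sets out from 4 and 26 and comes back at 32. Alkyne 4 is methylaluminated as in step 18 and the alane 30 is quenched with I2 (THF, −30 °C) to give (1E,5E,9E)-1-iodo-2,6,10,14-tetramethylpentadeca-1,5,9,13-tetraene F1. Diene 26 is hydroborated with 9-BBN to borane 27 as in step 16 and, without oxidation, cross-coupled with F1 (PdCl2(dppf), AsPh3, aq. K3PO4, THF/DMF, rt; B-alkyl Suzuki–Miyaura coupling) to give 32. The oxidation of step 16 and step 17 are then not needed.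

2. Step 13. C–O reductive elimination at the doubly ortho-substituted arylpalladium tertiary alkoxide may be slow, so that protodebromination or Z-to-E isomerisation of the styrene takes over. The fallback closes the ring through the quinone oxidation level instead, again without breaking the C2–O bond; it sets out from 15 and comes back at 23.
   - Commercial 1,4-dimethoxy-2,3-dimethylbenzene is iodinated (N-iodosuccinimide, CF3CO2H cat., MeCN) to 1-iodo-2,5-dimethoxy-3,4-dimethylbenzene F2.
   - Sonogashira coupling of F2 with 15 (as in step 11) gives (3R,6E,10E,14E)-1-(2,5-dimethoxy-3,4-dimethylphenyl)-3,7,11,15,19-pentamethylicosa-6,10,14,18-tetraen-1-yn-3-ol F3.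
   - Lindlar reduction (as in step 12) gives the Z alkene (1Z,3R,6E,10E,14E)-1-(2,5-dimethoxy-3,4-dimethylphenyl)-3,7,11,15,19-pentamethylicosa-1,6,10,14,18-pentaen-3-ol F4.
   - Oxidative demethylation with (NH4)2Ce(NO3)6 (MeCN/H2O, 0 °C) gives 2-[(1Z,3R,6E,10E,14E)-3-hydroxy-3,7,11,15,19-pentamethylicosa-1,6,10,14,18-pentaen-1-yl]-5,6-dimethylcyclohexa-2,5-diene-1,4-dione F5.
   - HC(OMe)3, MeOH and catalytic H2SO4 should close the tertiary hydroxyl onto the neighbouring quinone carbonyl as the cyclic methyl ketal (2R)-8a-methoxy-2,7,8-trimethyl-2-[(3E,7E,11E)-4,8,12,16-tetramethylheptadeca-3,7,11,15-tetraen-1-yl]-2H-chromen-6(8aH)-one F6. Intramolecular conjugate addition of the hydroxyl to the free quinone CH is the side path to watch.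
   - Reduction with ascorbic acid (or Zn/AcOH) should expel methanol and aromatise to (2R)-2,7,8-trimethyl-2-[(3E,7E,11E)-4,8,12,16-tetramethylheptadeca-3,7,11,15-tetraen-1-yl]-2H-chromen-6-ol F7.
   - Silylation (i-Pr3SiCl, imidazole, DMF) returns to 23.

3. Step 14. The ene step may not discriminate well enough between the terminal isopropylidene and the three internal trisubstituted alkenes, and the product may be over-oxidised. The fallback sets out from 23 and comes back at 24, which is then oxidised to 25 with MnO2 as in the second half of step 14.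
   - Terminal bromohydrin formation with N-bromosuccinimide in aqueous THF at 0 °C gives (6E,10E,14E)-3-bromo-2,6,10,14-tetramethyl-17-{(2R)-2,7,8-trimethyl-6-[(triisopropylsilyl)oxy]-2H-chromen-2-yl}heptadeca-6,10,14-trien-2-ol F8.
   - K2CO3/MeOH closes it to the terminal epoxide {[(2R)-2-[(3E,7E,11E)-14-(3,3-dimethyloxiran-2-yl)-4,8,12-trimethyltetradeca-3,7,11-trien-1-yl]-2,7,8-trimethyl-2H-chromen-6-yl]oxy}triisopropylsilane F9.
   - Periodic acid (H5IO6, THF/Et2O, 0 °C) cleaves it to (4E,8E,12E)-4,8,12-trimethyl-15-{(2R)-2,7,8-trimethyl-6-[(triisopropylsilyl)oxy]-2H-chromen-2-yl}pentadeca-4,8,12-trienal F10.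
   - E-selective Wittig olefination with Ph3P=C(CH3)CO2Et (CH2Cl2, rt) rebuilds the terminal unit as ethyl (2E,6E,10E,14E)-2,6,10,14-tetramethyl-17-{(2R)-2,7,8-trimethyl-6-[(triisopropylsilyl)oxy]-2H-chromen-2-yl}heptadeca-2,6,10,14-tetraenoate F11.
   - i-Bu2AlH (toluene, −78 °C) reduces F11 to 24.

**Further compounds**
F1 | step 18 | (1E,5E,9E)-1-iodo-2,6,10,14-tetramethylpentadeca-1,5,9,13-tetraene | CC(C)=CCC/C(C)=C/CC/C(C)=C/CC/C(C)=C/I
F2 | step 13 | 1-iodo-2,5-dimethoxy-3,4-dimethylbenzene | COc1cc(I)c(OC)c(C)c1C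
F3 | step 13 | (3R,6E,10E,14E)-1-(2,5-dimethoxy-3,4-dimethylphenyl)-3,7,11,15,19-pentamethylicosa-6,10,14,18-tetraen-1-yn-3-ol | CC(C)=CCC/C(C)=C/CC/C(C)=C/CC/C(C)=C/CC[C@@](C)(O)C#Cc1cc(OC)c(C)c(C)c1OC
F4 | step 13 | (1Z,3R,6E,10E,14E)-1-(2,5-dimethoxy-3,4-dimethylphenyl)-3,7,11,15,19-pentamethylicosa-1,6,10,14,18-pentaen-3-ol | CC(C)=CCC/C(C)=C/CC/C(C)=C/CC/C(C)=C/CC[C@@](C)(O)/C=C\c1cc(OC)c(C)c(C)c1OC
F5 | step 13 | 2-[(1Z,3R,6E,10E,14E)-3-hydroxy-3,7,11,15,19-pentamethylicosa-1,6,10,14,18-pentaen-1-yl]-5,6-dimethylcyclohexa-2,5-diene-1,4-dione | CC(C)=CCC/C(C)=C/CC/C(C)=C/CC/C(C)=C/CC[C@@](C)(O)/C=C\C1=CC(=O)C(C)=C(C)C1=O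
F6 | step 13 | (2R)-8a-methoxy-2,7,8-trimethyl-2-[(3E,7E,11E)-4,8,12,16-tetramethylheptadeca-3,7,11,15-tetraen-1-yl]-2H-chromen-6(8aH)-one (both 8a epimers) | CC(C)=CCC/C(C)=C/CC/C(C)=C/CC/C(C)=C/CC[C@]1(C)C=CC2=CC(=O)C(C)=C(C)C2(OC)O1
F7 | step 13 | (2R)-2,7,8-trimethyl-2-[(3E,7E,11E)-4,8,12,16-tetramethylheptadeca-3,7,11,15-tetraen-1-yl]-2H-chromen-6-ol | CC(C)=CCC/C(C)=C/CC/C(C)=C/CC/C(C)=C/CC[C@]1(C)C=Cc2cc(O)c(C)c(C)c2O1
F8 | step 14 | (6E,10E,14E)-3-bromo-2,6,10,14-tetramethyl-17-{(2R)-2,7,8-trimethyl-6-[(triisopropylsilyl)oxy]-2H-chromen-2-yl}heptadeca-6,10,14-trien-2-ol (both C3 epimers) | CC(C)(O)C(Br)CC/C(C)=C/CC/C(C)=C/CC/C(C)=C/CC[C@]1(C)C=Cc2cc(O[Si](C(C)C)(C(C)C)C(C)C)c(C)c(C)c2O1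
F9 | step 14 | {[(2R)-2-[(3E,7E,11E)-14-(3,3-dimethyloxiran-2-yl)-4,8,12-trimethyltetradeca-3,7,11-trien-1-yl]-2,7,8-trimethyl-2H-chromen-6-yl]oxy}triisopropylsilane (both oxirane epimers) | CC1(C)OC1CC/C(C)=C/CC/C(C)=C/CC/C(C)=C/CC[C@]2(C)C=Cc3cc(O[Si](C(C)C)(C(C)C)C(C)C)c(C)c(C)c3O2
F10 | step 14 | (4E,8E,12E)-4,8,12-trimethyl-15-{(2R)-2,7,8-trimethyl-6-[(triisopropylsilyl)oxy]-2H-chromen-2-yl}pentadeca-4,8,12-trienal | O=CCC/C(C)=C/CC/C(C)=C/CC/C(C)=C/CC[C@]1(C)C=Cc2cc(O[Si](C(C)C)(C(C)C)C(C)C)c(C)c(C)c2O1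
F11 | step 14 | ethyl (2E,6E,10E,14E)-2,6,10,14-tetramethyl-17-{(2R)-2,7,8-trimethyl-6-[(triisopropylsilyl)oxy]-2H-chromen-2-yl}heptadeca-2,6,10,14-tetraenoate | CCOC(=O)/C(C)=C/CC/C(C)=C/CC/C(C)=C/CC/C(C)=C/CC[C@]1(C)C=Cc2cc(O[Si](C(C)C)(C(C)C)C(C)C)c(C)c(C)c2O1
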